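The cyclohexene ring that is spiro-fused to C5 of the tetronate (CHEt–CH2–C(spiro)–C(Me)–CH=C(Me)) is the retron of a [4+2] cycloaddition between a 5-methylene tetronate and an (E,E)-1,3-diene. That diene hangs, through the (Z)-butenyl chain, on the same trans-decalin that carries the 3-acyl tetronate. One intramolecular Diels–Alder reaction should therefore close the cyclohexene and the 11-membered carbocycle together and set the spiro carbon, the quaternary methyl carbon and the ethyl-bearing carbon. The precursor is an open-chain decalin with a 3-acyl-4-methoxy-5-methylenebutenolide on C1 and a (2Z,5E,7E)-5,7-dimethyldeca-2,5,7-trienyl arm on C2.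

Key step: step 21

Remark: the 3-acyl tetronic acid is written as the enol tautomer of the target SMILES; its tautomers equilibrate, so the last step gives this compound. TBS = tert-butyldimethylsilyl. Decalin locants follow octahydronaphthalene numbering (C1 quaternary, C2 arm-bearing, C3=C4 olefin, C5–C7 oxygenated ring B).

**Steps**

Step 1
Reactants: 1 tert-butyl(but-3-yn-1-yloxy)dimethylsilane
Product: 3 (E)-tert-butyl[(4-iodobut-3-en-1-yl)oxy]dimethylsilane, via alkenylzirconocene chloride 2 (not isolated)
Conditions: Cp2Zr(H)Cl, THF, rt; then I2, 0 °C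
Reagents that add atoms: iodine, II
Why: Hydrozirconation of the terminal alkyne is syn and anti-Markovnikov and iodinolysis of the C–Zr bond goes with retention, so the (E)-vinyl iodide should form as one isomer.

Step 2
Reactants: 3 (E)-vinyl iodide; 4 acrolein
Product: 5 (2E,4E)-7-(TBS-oxy)hepta-2,4-dienal
Conditions: Pd(OAc)2 (cat.), Bu4NCl, NaHCO3, DMF, 40 °C
Reagents that add atoms: none
Why: Heck reaction under ligand-free phase-transfer conditions keeps the vinyl iodide geometry, and syn insertion/syn β-hydride elimination should give the new (E)-olefin.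

Step 3
Reactants: 5 dienal; 6 (S)-4-benzyl-3-propionyloxazolidin-2-one
Product: 8 (S)-4-benzyl-3-[(2R,3R,4E,6E)-9-(TBS-oxy)-3-hydroxy-2-methylnona-4,6-dienoyl]oxazolidin-2-one, via trimethylsilyl ether 7 (not isolated)
Conditions: MgCl2 (cat.), Et3N, TMSCl, EtOAc, rt; then MeOH, TFA (cat.), 0 °C
Reagents that add atoms: none
Why: Magnesium-halide-catalysed direct anti-aldol of an N-acyloxazolidinone (Evans anti-aldol): the chelated (Z)-magnesium enolate is attacked on the face away from the benzyl group through a boat transition state, which should set C2 (R) and C3 (R), anti, with the non-enolisable dienal; brief acid methanolysis removes only the O–SiMe3 group.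

Step 4
Reactants: 8 aldol adduct
Product: 9 (2R,3R,4E,6E)-9-(TBS-oxy)-3-hydroxy-N-methoxy-N,2-dimethylnona-4,6-dienamide
Conditions: AlMe3, MeNH(OMe)·HCl, CH2Cl2, −20 → 0 °C
Reagents that add atoms: N,O-dimethylhydroxylamine hydrochloride, CNOC.Cl
Why: Aluminium-amide transamination (Weinreb amide formation) is directed by the free β-hydroxyl as its aluminium alkoxide and cleaves the exocyclic imide carbonyl without touching C2 or C3.

Step 5
Reactants: 9 Weinreb amide
Product: 10 ethyl (4R,5R,6E,8E)-11-(TBS-oxy)-5-hydroxy-4-methyl-3-oxoundeca-6,8-dienoate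
Conditions: LiN(iPr)2, EtOAc, THF, −78 °C; then 9, −78 → −40 °C
Reagents that add atoms: ethyl acetate, CCOC(C)=O
Why: Claisen-type acylation of the lithium enolate of ethyl acetate by the Weinreb amide stops at the ketone through the chelated tetrahedral intermediate, and the β-keto ester enolate that results shields C4 from epimerisation.

Step 6
Reactants: 10 β-keto ester
Product: 12 ethyl (3S,4S,5R,6E,8E)-11-(TBS-oxy)-3,5-dihydroxy-4-methylundeca-6,8-dienoate, via diethylboron chelate 11 (not isolated)
Conditions: Et2BOMe, THF/MeOH, −78 °C; NaBH4; then MeOH (azeotrope)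
Reagents that add atoms: none
Why: Narasaka–Prasad reduction: axial hydride delivery to the half-chair boron chelate, in which the C4 methyl and the dienyl group are equatorial, should give the 3,5-syn diol and so the anti,anti stereotriad.

Step 7
Reactants: 12 syn-diol ester
Product: 13 ethyl (3S,4S,5R,6E,8E)-3,5,11-tris(TBS-oxy)-4-methylundeca-6,8-dienoate
Conditions: TBSOTf, 2,6-lutidine, CH2Cl2, −78 → 0 °C
Reagents that add atoms: tert-butyldimethylsilyl triflate, CC(C)(C)[Si](C)(C)OS(=O)(=O)C(F)(F)F
Why: Silylation of both secondary alcohols with the silyl triflate; two separate silyl ethers (not a cyclic acetal) let both oxygens sit equatorial in the later decalin-forming cycloaddition.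

Step 8
Reactants: 13 tris-silyl ester
Product: 14 (3S,4S,5R,6E,8E)-3,5,11-tris(TBS-oxy)-4-methylundeca-6,8-dienal
Conditions: iBu2AlH (1.1 equiv), CH2Cl2, −78 °C
Reagents that add atoms: none
Why: Half-reduction of the β-silyloxy ester at low temperature stops at the aldehyde through the stable aluminium hemiacetal.

Step 9
Reactants: 14 aldehyde; 15 2-(triphenylphosphoranylidene)propanal
Product: 16 (2E,5S,6S,7R,8E,10E)-5,7,13-tris(TBS-oxy)-2,6-dimethyltrideca-2,8,10-trienal
Conditions: toluene, 60 °C
Reagents that add atoms: none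
Why: Wittig reaction of the stabilised ylide gives the (E)-2-methyl enal; the temperature is kept below that of the uncatalysed cycloaddition.

Step 10
Reactants: 16 trienal
Product: 17 trans-fused octalin aldehyde (5,7-bis(TBS-oxy)-2-[2-(TBS-oxy)ethyl]-1,6-dimethyl-1,2,4a,5,6,7,8,8a-octahydronaphthalene-1-carbaldehyde; CHO, the C2 arm and H-8a on one face; C1 methyl, H-4a, both silyloxy groups and the C6 methyl on the other)
Conditions: Me2AlCl, CH2Cl2, −78 → −20 °C
Reagents that add atoms: none
Why: Lewis-acid-catalysed type 1 intramolecular Diels–Alder reaction of the 2,8,10-trienal: the CHO-endo transition state with a chair tether, both silyloxy groups equatorial and the C6 methyl axial, should give the trans ring fusion and set C1, C2, C4a and C8a relative to the stereotriad.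

Step 11
Reactants: 18 4-methoxyfuran-2(5H)-one (methyl tetronate)
Product: 20 5-[(dimethylamino)methyl]-4-methoxyfuran-2(5H)-one (racemic), via 5-lithio tetronate 19 (not isolated)
Conditions: LiN(iPr)2, THF, −78 °C; then Me2N=CH2 I
Reagents that add atoms: N,N-dimethylmethyleneiminium iodide (Eschenmoser's salt), C=[N+](C)C.[I-]
Why: γ-Deprotonation gives the 2-oxidofuran-type dienolate, which undergoes a Mannich reaction at C5 with the iminium salt.

Step 12
Reactants: 20 Mannich base
Product: 22 4-methoxy-5-methylenefuran-2(5H)-one, via trimethylammonium iodide 21 (not isolated)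
Conditions: MeI, CH2Cl2, rt; then aq. NaHCO3
Reagents that add atoms: none
Why: N-Methylation followed by base-induced E1cB (Hofmann-type) elimination, driven by the acidic C5–H, gives the exocyclic methylene.

Step 13
Reactants: 22 methylene butenolide; 17 octalin aldehyde
Product: 24 carbinol adduct (C3 of the butenolide bonded to the former CHO carbon; both carbinol epimers), via 3-lithio butenolide 23 (not isolated)
Conditions: LiN(iPr)2, THF, −78 °C (22); then 17, −78 → −40 °C
Reagents that add atoms: none
Why: With no C5–H left the amide base lithiates C3 (directed vinylic lithiation of a 4-alkoxybutenolide), and the vinyllithium adds 1,2 to the neopentyl aldehyde, the known way to join tetronates to quaternary octalin aldehydes; the new carbinol centre is removed in step 15.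

Step 14
Reactants: 24 carbinol
Product: 25 diol (primary alcohol on the C2 arm freed)
Conditions: HF·pyridine, pyridine, THF, 0 °C
Reagents that add atoms: none
Why: Buffered HF·pyridine cleaves the unhindered primary silyl ether much faster than the two hindered secondary ones.

Step 15
Reactants: 25 diol
Product: 26 keto aldehyde (3-acyl-4-methoxy-5-methylenebutenolide on C1; CH2CHO on C2)
Conditions: Dess–Martin periodinane, CH2Cl2, 0 °C → rt
Reagents that add atoms: none
Why: Dess–Martin oxidation converts both alcohols in one operation, the carbinol to the acyl butenolide and the primary alcohol to the aldehyde, under non-basic conditions that spare the methylene butenolide.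

Step 16
Reactants: 27 (E)-2-methylpent-2-enal; 28 ethyl 2-(triphenylphosphoranylidene)propanoate
Product: 29 ethyl (2E,4E)-2,4-dimethylhepta-2,4-dienoate
Conditions: CH2Cl2, 40 °C
Reagents that add atoms: none
Why: Wittig reaction of the stabilised ylide with the (E)-enal gives the (2E,4E)-dienoate.

Step 17
Reactants: 29 dienoate
Product: 30 (2E,4E)-2,4-dimethylhepta-2,4-dien-1-ol
Conditions: iBu2AlH, CH2Cl2, −78 °C
Reagents that add atoms: none
Why: 1,2-Reduction of the conjugated ester to the allylic alcohol.

Step 18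
Reactants: 30 dienol
Product: 31 (2E,4E)-1-bromo-2,4-dimethylhepta-2,4-diene
Conditions: PBr3, pyridine (cat.), Et2O, −10 °C
Reagents that add atoms: phosphorus tribromide, BrP(Br)Br
Why: SN2 conversion of the primary allylic alcohol into the bromide at low temperature without allylic transposition; used crude.

Step 19
Reactants: 31 dienyl bromide; 32 methyltriphenylphosphonium bromide
Product: 34 [(3E,5E)-3,5-dimethylocta-3,5-dien-1-yl]triphenylphosphonium bromide, via methylenetriphenylphosphorane 33 (not isolated)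
Conditions: n-BuLi, THF, 0 °C (32); then 31, −78 → 0 °C
Reagents that add atoms: none
Why: C-Alkylation of methylenetriphenylphosphorane by the primary allylic bromide (SN2) gives the one-carbon-homologated homoallylic phosphonium salt.

Step 20
Reactants: 34 phosphonium bromide; 26 keto aldehyde
Product: 36 cycloaddition precursor ((2Z,5E,7E)-5,7-dimethyldeca-2,5,7-trienyl arm on C2), via phosphonium ylide 35 (not isolated)
Conditions: NaN(SiMe3)2, THF, −78 °C (34); then 26, −78 → −20 °C
Reagents that add atoms: none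
Why: Wittig reaction of the non-stabilised ylide under lithium-free conditions gives the (Z)-olefin through the kinetically formed cis-oxaphosphetane; addition to the unhindered aldehyde at −78 °C should outrun attack on the neopentyl ketone or the methylene butenolide.

Step 21
Reactants: 36 cycloaddition precursor
Product: 37 spirotetronate macrocycle (4-O-methyl; bis-TBS ether)
Conditions: toluene (high dilution), BHT, 100 °C
Reagents that add atoms: none
Why: Thermal, concerted but asynchronous [4+2] cycloaddition of normal electron demand: the electron-rich (E,E)-diene adds suprafacially to the exocyclic methylene of the 3-acyl-4-methoxybutenolide, the ethyl-bearing terminus bonding to the CH2 carbon and the methyl-bearing terminus to C5 of the butenolide. The closest known reaction type is the macrocycle-forming intramolecular Diels–Alder reaction of 3-acyl-5-methylene tetronates that carry a remote diene, which closes 11-membered spirotetronate carbocycles on heating. Two rings close: the cyclohexene by the cycloaddition itself, and the 11-membered carbocycle as the tether ring of a type 1 (fused-mode) intramolecular Diels–Alder reaction, its last bond being the one between the tethered diene terminus and the spiro carbon. The cis relation of the ethyl group and the CH2 arm on the new ring follows from the (E,E) diene geometry; the spiro centre follows from the transition state with the ring oxygen endo and C4 of the butenolide exo, the mode the short tether (from the C4 side of the dienophile to the outer position of the diene terminus) can reach and the one 5-methylene tetronates prefer intermolecularly. Which diene face adds is left to the decalin: the acyl group and the C2 arm leave ring A on the same face, and with the (Z)-olefin as a rigid turn and the axial C1 methyl disfavouring the other fold, the diene should stack on the butenolide face that gives the configuration of 37. The step needs this facial selectivity and ring closure over dimerisation; the first rests on the decalin stereocentres and the tether and is the least certain point of the route, the second on high dilution, and regiochemistry is fixed because only one orientation is tether-allowed.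

Step 22
Reactants: 37 cycloadduct
Product: 38 3-acyl tetronic acid (bis-TBS ether)
Conditions: LiCl, DMSO, 50 °C; dilute HCl work-up
Reagents that add atoms: none
Why: SN2 O-demethylation of the vinylogous methyl ester by chloride releases the 3-acyl tetronic acid without touching the silyl ethers.

Step 23
Reactants: 38 bis-TBS ether
Product: 39 CNP0259772.1
Conditions: HF (48% aq.), MeCN, 0 °C → rt
Reagents that add atoms: none
Why: Acidic fluoride cleaves the two secondary silyl ethers; no stereocentre is affected.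

**Compound list**

1 | tert-butyl(but-3-yn-1-yloxy)dimethylsilane | C#CCCO[Si](C)(C)C(C)(C)C | starting material
2 | (E)-[4-(TBS-oxy)but-1-enyl]zirconocene chloride | Cl[Zr](/C=C/CCO[Si](C)(C)C(C)(C)C)(C1C=CC=C1)C1C=CC=C1 | intermediate
3 | (E)-tert-butyl[(4-iodobut-3-en-1-yl)oxy]dimethylsilane | I/C=C/CCO[Si](C)(C)C(C)(C)C | intermediate
4 | acrolein | C=CC=O | starting material
5 | (2E,4E)-7-(TBS-oxy)hepta-2,4-dienal | O=C/C=C/C=C/CCO[Si](C)(C)C(C)(C)C | intermediate
6 | (S)-4-benzyl-3-propionyloxazolidin-2-one | CCC(=O)N1[C@@H](Cc2ccccc2)COC1=O | starting material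
7 | O-trimethylsilyl ether of aldol adduct 8 | O=C1OC[C@H](Cc2ccccc2)N1C(=O)[C@H](C)[C@H](O[Si](C)(C)C)/C=C/C=C/CCO[Si](C)(C)C(C)(C)C | intermediate
8 | (S)-4-benzyl-3-[(2R,3R,4E,6E)-9-(TBS-oxy)-3-hydroxy-2-methylnona-4,6-dienoyl]oxazolidin-2-one | O=C1OC[C@H](Cc2ccccc2)N1C(=O)[C@H](C)[C@H](O)/C=C/C=C/CCO[Si](C)(C)C(C)(C)C | intermediate
9 | (2R,3R,4E,6E)-9-(TBS-oxy)-3-hydroxy-N-methoxy-N,2-dimethylnona-4,6-dienamide | CON(C)C(=O)[C@H](C)[C@H](O)/C=C/C=C/CCO[Si](C)(C)C(C)(C)C | intermediate
10 | ethyl (4R,5R,6E,8E)-11-(TBS-oxy)-5-hydroxy-4-methyl-3-oxoundeca-6,8-dienoate | CCOC(=O)CC(=O)[C@H](C)[C@H](O)/C=C/C=C/CCO[Si](C)(C)C(C)(C)C | intermediate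
11 | diethylboron chelate of 10 | CCOC(=O)CC1=[O+][B-](CC)(CC)O[C@@H]([C@H]1C)/C=C/C=C/CCO[Si](C)(C)C(C)(C)C | intermediate
12 | ethyl (3S,4S,5R,6E,8E)-11-(TBS-oxy)-3,5-dihydroxy-4-methylundeca-6,8-dienoate | CCOC(=O)C[C@H](O)[C@H](C)[C@H](O)/C=C/C=C/CCO[Si](C)(C)C(C)(C)C | intermediate
13 | ethyl (3S,4S,5R,6E,8E)-3,5,11-tris(TBS-oxy)-4-methylundeca-6,8-dienoate | CCOC(=O)C[C@H](O[Si](C)(C)C(C)(C)C)[C@H](C)[C@H](O[Si](C)(C)C(C)(C)C)/C=C/C=C/CCO[Si](C)(C)C(C)(C)C | intermediate
14 | (3S,4S,5R,6E,8E)-3,5,11-tris(TBS-oxy)-4-methylundeca-6,8-dienal | O=CC[C@H](O[Si](C)(C)C(C)(C)C)[C@H](C)[C@H](O[Si](C)(C)C(C)(C)C)/C=C/C=C/CCO[Si](C)(C)C(C)(C)C | intermediate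
15 | 2-(triphenylphosphoranylidene)propanal | CC(C=O)=P(c1ccccc1)(c1ccccc1)c1ccccc1 | starting material
16 | (2E,5S,6S,7R,8E,10E)-5,7,13-tris(TBS-oxy)-2,6-dimethyltrideca-2,8,10-trienal | O=C/C(C)=C/C[C@H](O[Si](C)(C)C(C)(C)C)[C@H](C)[C@H](O[Si](C)(C)C(C)(C)C)/C=C/C=C/CCO[Si](C)(C)C(C)(C)C | intermediate
17 | trans-fused octalin aldehyde (see step 10) | O=C[C@@]1(C)[C@@H]2C[C@H](O[Si](C)(C)C(C)(C)C)[C@H](C)[C@H](O[Si](C)(C)C(C)(C)C)[C@H]2C=C[C@H]1CCO[Si](C)(C)C(C)(C)C | intermediate
18 | 4-methoxyfuran-2(5H)-one | COC1=CC(=O)OC1 | starting material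
19 | 5-lithio-4-methoxyfuran-2(5H)-one | COC1=CC(=O)OC1[Li] | intermediate
20 | 5-[(dimethylamino)methyl]-4-methoxyfuran-2(5H)-one (racemic) | CN(C)CC1OC(=O)C=C1OC | intermediate
21 | [(3-methoxy-5-oxo-2,5-dihydrofuran-2-yl)methyl]trimethylammonium iodide | C[N+](C)(C)CC1OC(=O)C=C1OC.[I-] | intermediate
22 | 4-methoxy-5-methylenefuran-2(5H)-one | C=C1OC(=O)C=C1OC | intermediate
23 | 3-lithio-4-methoxy-5-methylenefuran-2(5H)-one | C=C1OC(=O)C([Li])=C1OC | intermediate
24 | carbinol from 23 and 17 (both carbinol epimers) | C=C1OC(=O)C(C(O)[C@@]2(C)[C@@H]3C[C@H](O[Si](C)(C)C(C)(C)C)[C@H](C)[C@H](O[Si](C)(C)C(C)(C)C)[C@H]3C=C[C@H]2CCO[Si](C)(C)C(C)(C)C)=C1OC | intermediate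
25 | diol (primary alcohol free) | C=C1OC(=O)C(C(O)[C@@]2(C)[C@@H]3C[C@H](O[Si](C)(C)C(C)(C)C)[C@H](C)[C@H](O[Si](C)(C)C(C)(C)C)[C@H]3C=C[C@H]2CCO)=C1OC | intermediate
26 | keto aldehyde | C=C1OC(=O)C(C(=O)[C@@]2(C)[C@@H]3C[C@H](O[Si](C)(C)C(C)(C)C)[C@H](C)[C@H](O[Si](C)(C)C(C)(C)C)[C@H]3C=C[C@H]2CC=O)=C1OC | intermediate
27 | (E)-2-methylpent-2-enal | CC/C=C(\C)C=O | starting material
28 | ethyl 2-(triphenylphosphoranylidene)propanoate | CCOC(=O)C(C)=P(c1ccccc1)(c1ccccc1)c1ccccc1 | starting material
29 | ethyl (2E,4E)-2,4-dimethylhepta-2,4-dienoate | CC/C=C(C)/C=C(\C)C(=O)OCC | intermediate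
30 | (2E,4E)-2,4-dimethylhepta-2,4-dien-1-ol | CC/C=C(C)/C=C(\C)CO | intermediate
31 | (2E,4E)-1-bromo-2,4-dimethylhepta-2,4-diene | CC/C=C(C)/C=C(\C)CBr | intermediate
32 | methyltriphenylphosphonium bromide | C[P+](c1ccccc1)(c1ccccc1)c1ccccc1.[Br-] | starting material
33 | methylenetriphenylphosphorane | C=P(c1ccccc1)(c1ccccc1)c1ccccc1 | intermediate
34 | [(3E,5E)-3,5-dimethylocta-3,5-dien-1-yl]triphenylphosphonium bromide | CC/C=C(C)/C=C(\C)CC[P+](c1ccccc1)(c1ccccc1)c1ccccc1.[Br-] | intermediate
35 | (3E,5E)-3,5-dimethylocta-3,5-dienylidenetriphenylphosphorane | CC/C=C(C)/C=C(\C)CC=P(c1ccccc1)(c1ccccc1)c1ccccc1 | intermediate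
36 | cycloaddition precursor (methylene acyl butenolide on C1, (2Z,5E,7E)-trienyl arm on C2) | C=C1OC(=O)C(C(=O)[C@@]2(C)[C@@H]3C[C@H](O[Si](C)(C)C(C)(C)C)[C@H](C)[C@H](O[Si](C)(C)C(C)(C)C)[C@H]3C=C[C@H]2C/C=C\C/C(C)=C/C(C)=C/CC)=C1OC | intermediate
37 | spirotetronate macrocycle, 4-O-methyl, bis-TBS ether | CC[C@@H]1C[C@]23OC(=O)C(C(=O)[C@@]4(C)[C@@H]5C[C@H](O[Si](C)(C)C(C)(C)C)[C@H](C)[C@H](O[Si](C)(C)C(C)(C)C)[C@H]5C=C[C@H]4C/C=C\C[C@]2(C)C=C1C)=C3OC | intermediate
38 | 3-acyl tetronic acid, bis-TBS ether | CC[C@@H]1C[C@]23OC(=O)/C(=C(\O)[C@@]4(C)[C@@H]5C[C@H](O[Si](C)(C)C(C)(C)C)[C@H](C)[C@H](O[Si](C)(C)C(C)(C)C)[C@H]5C=C[C@H]4C/C=C\C[C@]2(C)C=C1C)C3=O | intermediate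
39 | CNP0259772.1 | CC[C@@H]1C[C@]23OC(=O)/C(=C(\O)[C@@]4(C)[C@@H]5C[C@H](O)[C@H](C)[C@H](O)[C@H]5C=C[C@H]4C/C=C\C[C@]2(C)C=C1C)C3=O | target

**Step count and risks**

Total step count: 23. Longest linear sequence: 17 steps (steps 1–10, 13–15, 20–23).

Steps most likely to fail:

1. Step 21. The two carbonyl-exo transition states, one for each face of the diene, may not be differentiated well enough by the decalin, or ring closure may be slow enough for dimerisation to compete. The fallback is convergent and reagent-controlled; it sets out from bromide 31 and aldehyde 17 and returns to the route at 37. Bromide 31 is coupled with vinylmagnesium bromide (CuI cat., THF) to (4E,6E)-4,6-dimethylnona-1,4,6-triene F1. A thermal Diels–Alder reaction with (R)-2-tert-butyl-5-methylene-1,3-dioxolan-4-one (C=C1O[C@@H](C(C)(C)C)OC1=O), which reacts carbonyl-exo and on the face away from tert-butyl, gives spiro-dioxolanone F2. Methanolysis (NaOMe, MeOH) gives hydroxy ester F3, and ketenylidenetriphenylphosphorane (Ph3P=C=C=O, toluene, reflux; O-acylation then intramolecular Wittig) gives spiro methyl tetronate F4. Lithiation with LiN(iPr)2 gives 3-lithio tetronate F5, which adds to 17 to give carbinol F6. HF·pyridine then gives diol F7, Dess–Martin oxidation keto aldehyde F8, and Ph3P=CH2 the bis-allyl compound F9. Z-selective ring-closing metathesis with a molybdenum monoaryloxide pyrrolide alkylidene, Mo(NAr)(CHCMe2Ph)(NC4H4)(OAr′), closes the 11-membered ring to 37.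

2. Step 20. Conjugate addition of ylide 35 to the exocyclic methylene of 26, or proton transfer, may compete with olefination. The fallback reverses the order of cycloaddition and olefination; it sets out from 26 and 34 and returns at 37. The two are heated together (MeCN, 80 °C, concentrated) in a bimolecular Diels–Alder reaction of the same carbonyl-exo mode, which consumes the methylene group before any ylide exists and gives phosphonium aldehyde F10. KN(SiMe3)2 at high dilution then forms ylide F11, which closes the ring by an intramolecular Z-selective Wittig reaction. Facial control is lost in the bimolecular step, so the diastereomers would be separated after ring closure.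

3. Step 13. Anionic polymerisation of 22, or addition of the amide base to its methylene group during C3 lithiation, and sluggish addition to the neopentyl aldehyde may occur. The fallback needs no strong base; it sets out from 22 and 17 and returns at 24. Compound 22 is iodinated at C3 (N-iodosuccinimide, MeCN) to 3-iodo-4-methoxy-5-methylenefuran-2(5H)-one F12, which is coupled with 17 under Nozaki–Hiyama–Kishi conditions (CrCl2, NiCl2 cat., DMF), a method that tolerates hindered aldehydes.

Further compounds
F1 | step 21 | (4E,6E)-4,6-dimethylnona-1,4,6-triene | C=CC/C(C)=C/C(C)=C/CC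
F2 | step 21 | spiro-dioxolanone Diels–Alder adduct | CC[C@@H]1C[C@]3(O[C@@H](C(C)(C)C)OC3=O)[C@](C)(CC=C)C=C1C
F3 | step 21 | methyl 1-hydroxycyclohexenecarboxylate from F2 | CC[C@@H]1C[C@@](O)(C(=O)OC)[C@](C)(CC=C)C=C1C
F4 | step 21 | spiro methyl tetronate with allyl group | CC[C@@H]1C[C@]2(OC(=O)C=C2OC)[C@](C)(CC=C)C=C1C
F5 | step 21 | 3-lithio derivative of F4 | CC[C@@H]1C[C@]2(OC(=O)C([Li])=C2OC)[C@](C)(CC=C)C=C1C
F6 | step 21 | carbinol from F5 and 17 | CC[C@@H]1C[C@]2(OC(=O)C(C(O)[C@@]3(C)[C@@H]4C[C@H](O[Si](C)(C)C(C)(C)C)[C@H](C)[C@H](O[Si](C)(C)C(C)(C)C)[C@H]4C=C[C@H]3CCO[Si](C)(C)C(C)(C)C)=C2OC)[C@](C)(CC=C)C=C1C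
F7 | step 21 | diol from F6 | CC[C@@H]1C[C@]2(OC(=O)C(C(O)[C@@]3(C)[C@@H]4C[C@H](O[Si](C)(C)C(C)(C)C)[C@H](C)[C@H](O[Si](C)(C)C(C)(C)C)[C@H]4C=C[C@H]3CCO)=C2OC)[C@](C)(CC=C)C=C1C
F8 | step 21 | keto aldehyde from F7 | CC[C@@H]1C[C@]2(OC(=O)C(C(=O)[C@@]3(C)[C@@H]4C[C@H](O[Si](C)(C)C(C)(C)C)[C@H](C)[C@H](O[Si](C)(C)C(C)(C)C)[C@H]4C=C[C@H]3CC=O)=C2OC)[C@](C)(CC=C)C=C1C
F9 | step 21 | bis-allyl metathesis precursor | CC[C@@H]1C[C@]2(OC(=O)C(C(=O)[C@@]3(C)[C@@H]4C[C@H](O[Si](C)(C)C(C)(C)C)[C@H](C)[C@H](O[Si](C)(C)C(C)(C)C)[C@H]4C=C[C@H]3CC=C)=C2OC)[C@](C)(CC=C)C=C1C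
F10 | step 20 | phosphonium aldehyde from bimolecular Diels–Alder reaction of 26 and 34 | CC[C@@H]1C[C@]2(OC(=O)C(C(=O)[C@@]3(C)[C@@H]4C[C@H](O[Si](C)(C)C(C)(C)C)[C@H](C)[C@H](O[Si](C)(C)C(C)(C)C)[C@H]4C=C[C@H]3CC=O)=C2OC)[C@](C)(CC[P+](c5ccccc5)(c6ccccc6)c7ccccc7)C=C1C.[Br-]
F11 | step 20 | ylide from F10 | CC[C@@H]1C[C@]2(OC(=O)C(C(=O)[C@@]3(C)[C@@H]4C[C@H](O[Si](C)(C)C(C)(C)C)[C@H](C)[C@H](O[Si](C)(C)C(C)(C)C)[C@H]4C=C[C@H]3CC=O)=C2OC)[C@](C)(CC=P(c5ccccc5)(c6ccccc6)c7ccccc7)C=C1C
F12 | step 13 | 3-iodo-4-methoxy-5-methylenefuran-2(5H)-one | C=C1OC(=O)C(I)=C1OC
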